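**Plan**

- Cuts, in labdane numbering: first the C2 acetate and the C2–O configuration (oxidation–reduction at the end), then C12–C13 (iron-catalysed sp3–sp2 coupling with a (Z)-enol triflate), then C8=C17 (methylenation of an 8-ketone), and last C5–C6 and C9–C10 of ring B together. What remains is a ring A enol triflate from (4R,6R)-actinol and a six-carbon (Z)-iododiene.
- Enabling feature: ring B is fused to ring A through C5–C10, so at the diene level (C5=C6–C7=C8) it is the electrocyclization product of a triene C10=C5–C6=C7–C8=C9. Its C10=C5 end is the tetrasubstituted ring A alkene that carries C20, the pattern of the previtamin D to pyrocalciferol closure.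
- Forward: ring A is bought. One flask joins C5–C6 (Negishi coupling) and closes C9–C10 (6π), giving ring B as a silyl dienol ether. Then follow the 8-ketone, the trans ring fusion, the exocyclic methylene, the side chain and the C2 adjustment.
- Stereochemistry: the only bought centre is the actinol carbinol (C2, carried with the configuration opposite to the target). In the ring closure the syn-axial C19 and C20 methyls keep its silyl ether equatorial and so fix C10. C5 (radical hydrogenation) and C9 (equilibration) follow from C10. The same two axial methyls then steer hydride to the α face of the 2-ketone to give the axial 2β-alcohol. The 13Z geometry is carried over from the enol triflate.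

Key step: step 6

Remark: labdane numbering is used for all bicyclic compounds (ring A = C1–C5 and C10, ring B = C5–C10, C17 on C8, C18 and C19 on C4, C20 on C10; β is the face of C20); compounds 1 and 4 are taken as catalogue chemicals.

**Route**

Step 1
Reactants: 1 (4R,6R)-4-hydroxy-2,2,6-trimethylcyclohexan-1-one ((4R,6R)-actinol)
Product: 2 (4R,6R)-4-(tert-butyldiphenylsilyloxy)-2,2,6-trimethylcyclohexan-1-one
Conditions: TBDPSCl, imidazole, DMF, 22 °C
Reagents that add atoms: TBDPSCl, CC(C)(C)[Si](Cl)(c1ccccc1)c1ccccc1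
Why: Silyl ether formation on the unhindered secondary alcohol is routine, and the bulky, acid-stable ether later serves as the equatorial anchor in the ring closure.

Step 2
Reactants: 2 (4R,6R)-4-(tert-butyldiphenylsilyloxy)-2,2,6-trimethylcyclohexan-1-one
Product: 3 (4R)-4-(tert-butyldiphenylsilyloxy)-2,6,6-trimethylcyclohex-1-en-1-yl trifluoromethanesulfonate
Conditions: LDA, THF, −78 → 0 °C; PhNTf2, −78 → 22 °C
Reagents that add atoms: PhNTf2, O=S(=O)(N(c1ccccc1)S(=O)(=O)C(F)(F)F)C(F)(F)F
Why: The ketone can enolize only toward the methine carbon because the other α-carbon is quaternary, so a single tetrasubstituted enolate should form and be trapped on oxygen (enol triflate formation, as with 2,2,6-trimethylcyclohexanone); the methine stereocenter is erased on purpose.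

Step 3
Reactants: 4 4-chloro-N-methoxy-N-methylbutanamide
Product: 5 6-chlorohex-1-yn-3-one
Conditions: HC≡CMgBr, THF, 0 °C; inverse quench into cold aq. HCl
Reagents that add atoms: ethynylmagnesium bromide, C#C[Mg]Br
Why: Weinreb ketone synthesis: the chelated tetrahedral intermediate should survive until the acidic inverse quench, which also keeps the liberated amine from adding to the ynone.

Step 4
Reactants: 5 6-chlorohex-1-yn-3-one
Product: 6 (Z)-6-chloro-1-iodohex-1-en-3-one
Conditions: NaI, AcOH, 22 °C
Reagents that add atoms: NaI, [Na+].[I-]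
Why: Hydroiodination of an ynone with NaI in AcOH is a kinetic anti conjugate addition that should give the (Z)-β-iodoenone, the geometry needed for the cis C6=C7 bond of the triene.

Step 5
Reactants: 6 (Z)-6-chloro-1-iodohex-1-en-3-one
Product: 7 (1Z,3Z)-3-(tert-butyldimethylsilyloxy)-6-chloro-1-iodohexa-1,3-diene
Conditions: TBSOTf, i-Pr2NEt, CH2Cl2, −78 → −20 °C
Reagents that add atoms: TBSOTf, CC(C)(C)[Si](C)(C)OS(=O)(=O)C(F)(F)F
Why: Soft enolization (silyl enol ether formation) with a non-nucleophilic base should silylate the only enolizable side of the ketone to the preferred (Z)-enol ether without addition–elimination at the vinyl iodide.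

Step 6
Reactants: 7 (1Z,3Z)-3-(tert-butyldimethylsilyloxy)-6-chloro-1-iodohexa-1,3-diene; 3 (4R)-4-(tert-butyldiphenylsilyloxy)-2,6,6-trimethylcyclohex-1-en-1-yl trifluoromethanesulfonate
Product: 11 8-(tert-butyldimethylsilyloxy)-2α-(tert-butyldiphenylsilyloxy)-12-chloro-9βH-13,14,15,16,17-pentanorlabda-5,7-diene, via dienyllithium 8 (not isolated), via dienylzinc chloride 9 (not isolated), via silyloxytriene 10 (not isolated)
Conditions: 7, t-BuLi (2 equiv), Et2O, −78 °C; ZnCl2, THF, −78 → 0 °C; 3, Pd(PPh3)4 (5 mol %), 45 °C; then toluene, i-Pr2NEt, 140 °C (sealed tube)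
Reagents that add atoms: none
Why: Iodine–lithium exchange and transmetalation give the (Z)-dienylzinc 9, which zerovalent palladium couples with the hindered enol triflate 3 with retention (Negishi coupling, C5–C6), and the resulting (Z)-hexatriene 10 then closes thermally by 6π-electrocyclization (C9–C10); the closest known reaction type is a cross-coupling/6π-electrocyclization cascade, and the closure itself is the previtamin D to pyrocalciferol reaction, which forms the same C9–C10 bond next to an angular methyl. Ring B is the only ring closed, by a thermally allowed disrotatory six-electron closure of the C10=C5–C6=C7–C8=C9 triene. C10 is set by torquoselectivity: in the chair-like transition state C20 turns axial on ring A, syn to the axial C19 methyl, so the bulky C2 silyl ether should stay equatorial, which places C20 trans to the C2 oxygen. C9 follows from the (Z)-enol ether geometry and disrotation (H9 cis to C20) and is corrected in step 8 next to the C8 ketone. The step needs the closure to win over the [1,7]-hydrogen shift from C20, which is reversible and only returns triene, and needs the cis C6=C7 geometry, which the stereoretentive exchange and coupling of the (1Z)-iodide secure.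

Step 7
Reactants: 11 8-(tert-butyldimethylsilyloxy)-2α-(tert-butyldiphenylsilyloxy)-12-chloro-9βH-13,14,15,16,17-pentanorlabda-5,7-diene
Product: 12 2α-(tert-butyldiphenylsilyloxy)-12-chloro-9βH-13,14,15,16,17-pentanorlabd-5-en-8-one
Conditions: HF·pyridine, pyridine, THF, 0 °C
Reagents that add atoms: none
Why: Fluoride should cleave the silyl dienol ether far faster than the hindered alkyl TBDPS ether, and the dienol is protonated kinetically at the α-carbon C7 (deconjugative hydrolysis of a dienol ether), which leaves the C5=C6 alkene for the next step.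

Step 8
Reactants: 12 2α-(tert-butyldiphenylsilyloxy)-12-chloro-9βH-13,14,15,16,17-pentanorlabd-5-en-8-one
Product: 14 2α-(tert-butyldiphenylsilyloxy)-12-chloro-13,14,15,16,17-pentanor-5α,9αH-labdan-8-one, via 9-epi ketone 13 (not isolated)
Conditions: Mn(dpm)3 (dpm = dipivaloylmethanate, 10 mol %), PhSiH3, t-BuOOH, i-PrOH, 22 °C; then aq. HCl, THF, 40 °C
Reagents that add atoms: none
Why: Mukaiyama-type hydrogen atom transfer hydrogenation puts H on C6, and the tertiary C5 radical should take its hydrogen on the α face, opposite the axial C19 and C20 methyls, to give the trans-decalin; acid-catalysed enolization (chosen over base because a γ-chloro ketone enolate could close a cyclopropane) then moves the C9 side chain to the equatorial β position.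

Step 9
Reactants: 14 2α-(tert-butyldiphenylsilyloxy)-12-chloro-13,14,15,16,17-pentanor-5α,9αH-labdan-8-one
Product: 15 2α-(tert-butyldiphenylsilyloxy)-12-chloro-13,14,15,16-tetranorlabd-8(17)-ene
Conditions: Zn, CH2Br2, TiCl4, THF/CH2Cl2, 0 → 22 °C
Reagents that add atoms: CH2Br2, BrCBr
Why: Takai–Lombardo methylenation is non-basic and suited to hindered, epimerizable ketones, so C9 should stay equatorial and the γ-chloro ketone is not enolized.

Step 10
Reactants: 16 methyl acetoacetate (methyl 3-oxobutanoate)
Product: 17 methyl (Z)-3-(trifluoromethylsulfonyloxy)but-2-enoate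
Conditions: Tf2O, aq. LiOH, toluene, 5 °C
Reagents that add atoms: Tf2O, O=S(=O)(OS(=O)(=O)C(F)(F)F)C(F)(F)F
Why: Triflation of the chelated lithium enolate of a β-keto ester under aqueous LiOH conditions (stereoselective enol triflate formation) should give the (Z)-isomer, which stores the 13Z geometry.

Step 11
Reactants: 15 2α-(tert-butyldiphenylsilyloxy)-12-chloro-13,14,15,16-tetranorlabd-8(17)-ene; 17 methyl (Z)-3-(trifluoromethylsulfonyloxy)but-2-enoate
Product: 19 methyl 2α-(tert-butyldiphenylsilyloxy)labda-8(17),13Z-dien-15-oate, via Grignard reagent 18 (not isolated)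
Conditions: 15, Mg, THF, 60 °C; then 17, Fe(acac)3 (5 mol %), THF/NMP, −30 °C
Reagents that add atoms: none
Why: The primary chloride gives a Grignard reagent that low-valent iron should couple with the enol triflate faster than it attacks the ester and with retention of alkene geometry (iron-catalysed Kumada-type sp3–sp2 cross-coupling), so C12–C13 and the 13Z alkene arise together.

Step 12
Reactants: 19 methyl 2α-(tert-butyldiphenylsilyloxy)labda-8(17),13Z-dien-15-oate
Product: 20 methyl 2α-hydroxylabda-8(17),13Z-dien-15-oate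
Conditions: TBAF, AcOH, THF, 45 °C
Reagents that add atoms: none
Why: Buffered fluoride desilylation should free the equatorial 2α-alcohol without touching the enoate or the exocyclic alkene.

Step 13
Reactants: 20 methyl 2α-hydroxylabda-8(17),13Z-dien-15-oate
Product: 21 methyl 2-oxolabda-8(17),13Z-dien-15-oate
Conditions: Dess–Martin periodinane, pyridine, CH2Cl2, 22 °C
Reagents that add atoms: none
Why: Dess–Martin oxidation converts the secondary alcohol into the 2-ketone under near-neutral conditions, and no centre can epimerize because C1 and C3 are flanked by the quaternary C10 and C4.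

Step 14
Reactants: 21 methyl 2-oxolabda-8(17),13Z-dien-15-oate
Product: 22 methyl 2β-hydroxylabda-8(17),13Z-dien-15-oate
Conditions: NaBH4, MeOH, −20 → 0 °C
Reagents that add atoms: none
Why: Hydride reduction of the cyclohexanone: the axial C19 and C20 methyls both shield the β face of C2, so hydride should attack from the α face (equatorial attack) and give the axial 2β-alcohol (2R), while the enoate is not reduced.

Step 15
Reactants: 22 methyl 2β-hydroxylabda-8(17),13Z-dien-15-oate
Product: 23 2β-hydroxylabda-8(17),13Z-dien-15-oic acid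
Conditions: LiOH, THF/MeOH/H2O, 40 °C; then aq. HCl to pH 3
Reagents that add atoms: LiOH, [Li+].[OH-]
Why: Saponification before acetylation avoids having to tell two esters apart at the end, and mild LiOH should not isomerize the β,β-disubstituted (Z)-enoate.

Step 16
Reactants: 23 2β-hydroxylabda-8(17),13Z-dien-15-oic acid
Product: 25 (2R,5S,9S,10S)-2β-acetoxylabda-8(17),13Z-dien-15-oic acid (CNP0255148.1), via mixed anhydride 24 (not isolated)
Conditions: Ac2O, DMAP, pyridine, 40 °C; then H2O, THF, 22 °C
Reagents that add atoms: Ac2O, CC(=O)OC(C)=O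
Why: DMAP-catalysed acetylation should esterify the hindered axial alcohol, and the mixed anhydride formed at the carboxyl group is hydrolysed in the aqueous stage because an anhydride is far more labile than the hindered acetate.

**Compound list**

1 | (4R,6R)-4-hydroxy-2,2,6-trimethylcyclohexan-1-one ((4R,6R)-actinol) | O=C1C(C)(C)C[C@H](O)C[C@H]1C | starting material
2 | (4R,6R)-4-(tert-butyldiphenylsilyloxy)-2,2,6-trimethylcyclohexan-1-one | O=C1C(C)(C)C[C@H](O[Si](c2ccccc2)(c2ccccc2)C(C)(C)C)C[C@H]1C | intermediate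
3 | (4R)-4-(tert-butyldiphenylsilyloxy)-2,6,6-trimethylcyclohex-1-en-1-yl trifluoromethanesulfonate | CC1=C(OS(=O)(=O)C(F)(F)F)C(C)(C)C[C@H](O[Si](c2ccccc2)(c2ccccc2)C(C)(C)C)C1 | intermediate
4 | 4-chloro-N-methoxy-N-methylbutanamide | CON(C)C(=O)CCCCl | starting material
5 | 6-chlorohex-1-yn-3-one | C#CC(=O)CCCCl | intermediate
6 | (Z)-6-chloro-1-iodohex-1-en-3-one | I/C=C\C(=O)CCCCl | intermediate
7 | (1Z,3Z)-3-(tert-butyldimethylsilyloxy)-6-chloro-1-iodohexa-1,3-diene | I/C=C\C(O[Si](C)(C)C(C)(C)C)=C\CCCl | intermediate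
8 | [(1Z,3Z)-3-(tert-butyldimethylsilyloxy)-6-chlorohexa-1,3-dienyl]lithium | [Li]/C=C\C(O[Si](C)(C)C(C)(C)C)=C\CCCl | intermediate
9 | [(1Z,3Z)-3-(tert-butyldimethylsilyloxy)-6-chlorohexa-1,3-dienyl]zinc chloride | Cl[Zn]/C=C\C(O[Si](C)(C)C(C)(C)C)=C\CCCl | intermediate
10 | (4R)-1-[(1Z,3Z)-3-(tert-butyldimethylsilyloxy)-6-chlorohexa-1,3-dienyl]-4-(tert-butyldiphenylsilyloxy)-2,6,6-trimethylcyclohexene | CC1=C(/C=C\C(O[Si](C)(C)C(C)(C)C)=C\CCCl)C(C)(C)C[C@H](O[Si](c2ccccc2)(c2ccccc2)C(C)(C)C)C1 | intermediate
11 | 8-(tert-butyldimethylsilyloxy)-2α-(tert-butyldiphenylsilyloxy)-12-chloro-9βH-13,14,15,16,17-pentanorlabda-5,7-diene | CC(C)(C)[Si](C)(C)OC1=CC=C2C(C)(C)C[C@H](O[Si](c3ccccc3)(c3ccccc3)C(C)(C)C)C[C@]2(C)[C@@H]1CCCl | intermediate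
12 | 2α-(tert-butyldiphenylsilyloxy)-12-chloro-9βH-13,14,15,16,17-pentanorlabd-5-en-8-one | O=C1CC=C2C(C)(C)C[C@H](O[Si](c3ccccc3)(c3ccccc3)C(C)(C)C)C[C@]2(C)[C@@H]1CCCl | intermediate
13 | 2α-(tert-butyldiphenylsilyloxy)-12-chloro-13,14,15,16,17-pentanor-5α,9βH-labdan-8-one (9-epi ketone) | O=C1CC[C@H]2C(C)(C)C[C@H](O[Si](c3ccccc3)(c3ccccc3)C(C)(C)C)C[C@]2(C)[C@@H]1CCCl | intermediate
14 | 2α-(tert-butyldiphenylsilyloxy)-12-chloro-13,14,15,16,17-pentanor-5α,9αH-labdan-8-one | O=C1CC[C@H]2C(C)(C)C[C@H](O[Si](c3ccccc3)(c3ccccc3)C(C)(C)C)C[C@]2(C)[C@H]1CCCl | intermediate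
15 | 2α-(tert-butyldiphenylsilyloxy)-12-chloro-13,14,15,16-tetranorlabd-8(17)-ene | C=C1CC[C@H]2C(C)(C)C[C@H](O[Si](c3ccccc3)(c3ccccc3)C(C)(C)C)C[C@]2(C)[C@H]1CCCl | intermediate
16 | methyl acetoacetate | CC(=O)CC(=O)OC | starting material
17 | methyl (Z)-3-(trifluoromethylsulfonyloxy)but-2-enoate | C/C(OS(=O)(=O)C(F)(F)F)=C/C(=O)OC | intermediate
18 | [2α-(tert-butyldiphenylsilyloxy)-13,14,15,16-tetranorlabd-8(17)-en-12-yl]magnesium chloride | C=C1CC[C@H]2C(C)(C)C[C@H](O[Si](c3ccccc3)(c3ccccc3)C(C)(C)C)C[C@]2(C)[C@H]1CC[Mg]Cl | intermediate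
19 | methyl 2α-(tert-butyldiphenylsilyloxy)labda-8(17),13Z-dien-15-oate | C=C1CC[C@H]2C(C)(C)C[C@H](O[Si](c3ccccc3)(c3ccccc3)C(C)(C)C)C[C@]2(C)[C@H]1CC/C(C)=C\C(=O)OC | intermediate
20 | methyl 2α-hydroxylabda-8(17),13Z-dien-15-oate | C=C1CC[C@H]2C(C)(C)C[C@H](O)C[C@]2(C)[C@H]1CC/C(C)=C\C(=O)OC | intermediate
21 | methyl 2-oxolabda-8(17),13Z-dien-15-oate | C=C1CC[C@H]2C(C)(C)CC(=O)C[C@]2(C)[C@H]1CC/C(C)=C\C(=O)OC | intermediate
22 | methyl 2β-hydroxylabda-8(17),13Z-dien-15-oate | C=C1CC[C@H]2C(C)(C)C[C@@H](O)C[C@]2(C)[C@H]1CC/C(C)=C\C(=O)OC | intermediate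
23 | 2β-hydroxylabda-8(17),13Z-dien-15-oic acid | C=C1CC[C@H]2C(C)(C)C[C@@H](O)C[C@]2(C)[C@H]1CC/C(C)=C\C(=O)O | intermediate
24 | acetic 2β-acetoxylabda-8(17),13Z-dien-15-oic anhydride | C=C1CC[C@H]2C(C)(C)C[C@@H](OC(C)=O)C[C@]2(C)[C@H]1CC/C(C)=C\C(=O)OC(C)=O | intermediate
25 | (2R,5S,9S,10S)-2β-acetoxylabda-8(17),13Z-dien-15-oic acid (CNP0255148.1) | C=C1CC[C@H]2C(C)(C)C[C@@H](OC(C)=O)C[C@]2(C)[C@H]1CC/C(C)=C\C(=O)O | target

**Counts**

Total step count: 16.
Longest linear sequence: 13 steps (4 → 25 through steps 3, 4, 5, 6, 7, 8, 9, 11, 12, 13, 14, 15, 16).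

**Three steps most likely to fail**

1. Step 6. The thermal ring closure may lose to the [1,7]-hydrogen shift from C20, silyl transfer from oxygen to carbon may occur in the lithiated diene, or the triene may close on both faces of ring A. The fallback sets out from 3 and 6 and comes back at 12; it makes the two bonds in separate events and closes the ring as an enolate at low temperature. Triflate 3 is borylated (B2pin2, PdCl2(dppf), KOAc, dioxane, 80 °C) to (4R)-4-(tert-butyldiphenylsilyloxy)-2,6,6-trimethylcyclohex-1-enylboronic acid pinacol ester F1. Suzuki coupling of this boronate with iodoenone 6 (Pd(PPh3)4, K3PO4, THF/H2O, 40 °C) should give the (Z)-dienone F2. KHMDS (THF, −78 °C) converts it into the potassium trienolate F3. Its closure on warming to −20 °C and protonation at C7 on quenching with AcOH should give 12. The closure has to be faster than alkylation of the enolate by the remote chloride, which the low temperature favours.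

2. Step 8. Hydrogen delivery to the C5 radical may be poorly face-selective because the C9 substituent is still axial on the α face, and the β,γ-enone may slip into conjugation before it is reduced. The fallback sets out from 12 and comes back at 14; it sets C5 by equilibration instead of radical capture. Acid (TsOH, CHCl3, 50 °C) moves the alkene into conjugation through the dienol, which equilibrates C5 (γ) and C9 (α′) and should favour the trans-fused 2α-(tert-butyldiphenylsilyloxy)-12-chloro-13,14,15,16,17-pentanor-5α,9αH-labd-6-en-8-one F4. Hydrogenation of its disubstituted C6=C7 bond (H2, Pd/C, EtOAc) gives 14.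

3. Step 11. Grignard formation from the primary chloride may be slow or accompanied by Wurtz coupling, and the iron coupling may erode the Z geometry or lose to attack on the ester. The fallback sets out from 15 and comes back at 19; it builds the Z alkene by syn-carbocupration instead of transferring it from an enol triflate. Finkelstein exchange (NaI, acetone, 56 °C) gives 2α-(tert-butyldiphenylsilyloxy)-12-iodo-13,14,15,16-tetranorlabd-8(17)-ene F5. Alkylation of lithium (trimethylsilyl)acetylide (THF/DMPU, −20 → 22 °C) gives 2α-(tert-butyldiphenylsilyloxy)-14-(trimethylsilyl)-15,16-dinorlabd-8(17)-en-13-yne F6. K2CO3 in MeOH gives 2α-(tert-butyldiphenylsilyloxy)-15,16-dinorlabd-8(17)-en-13-yne F7. Deprotonation with n-BuLi and trapping with ClCO2Me gives methyl 2α-(tert-butyldiphenylsilyloxy)-16-norlabd-8(17)-en-13-yn-15-oate F8. Me2CuLi (THF, −78 °C) adds methyl and copper syn across the alkyne, and protonation at −78 °C should give 19 with the chain cis to the ester.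

Further compounds
F1 | step 6 | (4R)-4-(tert-butyldiphenylsilyloxy)-2,6,6-trimethylcyclohex-1-enylboronic acid pinacol ester | CC1=C(B2OC(C)(C)C(C)(C)O2)C(C)(C)C[C@H](O[Si](c2ccccc2)(c2ccccc2)C(C)(C)C)C1
F2 | step 6 | (Z)-1-[(4R)-4-(tert-butyldiphenylsilyloxy)-2,6,6-trimethylcyclohex-1-enyl]-6-chlorohex-1-en-3-one | CC1=C(/C=C\C(=O)CCCCl)C(C)(C)C[C@H](O[Si](c2ccccc2)(c2ccccc2)C(C)(C)C)C1
F3 | step 6 | potassium (1Z,3Z)-1-[(4R)-4-(tert-butyldiphenylsilyloxy)-2,6,6-trimethylcyclohex-1-enyl]-6-chlorohexa-1,3-dien-3-olate | CC1=C(/C=C\C([O-])=C\CCCl)C(C)(C)C[C@H](O[Si](c2ccccc2)(c2ccccc2)C(C)(C)C)C1.[K+]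
F4 | step 8 | 2α-(tert-butyldiphenylsilyloxy)-12-chloro-13,14,15,16,17-pentanor-5α,9αH-labd-6-en-8-one | O=C1C=C[C@H]2C(C)(C)C[C@H](O[Si](c3ccccc3)(c3ccccc3)C(C)(C)C)C[C@]2(C)[C@H]1CCCl
F5 | step 11 | 2α-(tert-butyldiphenylsilyloxy)-12-iodo-13,14,15,16-tetranorlabd-8(17)-ene | C=C1CC[C@H]2C(C)(C)C[C@H](O[Si](c3ccccc3)(c3ccccc3)C(C)(C)C)C[C@]2(C)[C@H]1CCI
F6 | step 11 | 2α-(tert-butyldiphenylsilyloxy)-14-(trimethylsilyl)-15,16-dinorlabd-8(17)-en-13-yne | C=C1CC[C@H]2C(C)(C)C[C@H](O[Si](c3ccccc3)(c3ccccc3)C(C)(C)C)C[C@]2(C)[C@H]1CCC#C[Si](C)(C)C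
F7 | step 11 | 2α-(tert-butyldiphenylsilyloxy)-15,16-dinorlabd-8(17)-en-13-yne | C=C1CC[C@H]2C(C)(C)C[C@H](O[Si](c3ccccc3)(c3ccccc3)C(C)(C)C)C[C@]2(C)[C@H]1CCC#C
F8 | step 11 | methyl 2α-(tert-butyldiphenylsilyloxy)-16-norlabd-8(17)-en-13-yn-15-oate | C=C1CC[C@H]2C(C)(C)C[C@H](O[Si](c3ccccc3)(c3ccccc3)C(C)(C)C)C[C@]2(C)[C@H]1CCC#CC(=O)OC
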